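**Retrosynthetic overview**

1. Atom labels follow the elemane skeleton: C10 carries the C14 methyl and the C1=C2 vinyl, C5 carries C4(=C15)–C3HO, C6 carries the angelate (O6), C7–C11(=C13)–C12(=O)–O8–C8 is the lactone, and C9 carries the methacrylate (O9). The last operations are oxidation of C12, the two acylations, and unmasking of C3/C15.
2. The key disconnection cuts C6–C7 and C9–C10. Each is the Cα–Cβ bond of a homoallylic alcohol (O6–C6–C7–C11=C13 and O9–C9–C10–C1=C2), so both can come from carbonyl allylations joined in a single [3+3] annulation of an allylic bromide fragment (C10–C5–C6) with an aldehyde fragment (C7–C8–C9).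
3. The enabling feature is that C3 of the C5 side chain and O9 are cis-1,3 on the cyclohexane. With C3 at the acid level they can be tied as a temporary six-membered lactone (C5–C4–C3(=O)–O9–C9). Forming this lactone from a pseudo-ester releases the C6 aldehyde, and the bridge holds the chair in which the second allylation gives O6 trans to C11.
4. C12 is carried as CH2 so that O8 is a chelating ring ether during the first allylation and the 2,5-dihydrofuran fixes the allyl geometry and the cis ring fusion.
5. Ring order: dihydrofuran (ring-closing metathesis), then in the key step the δ-lactone followed by the cyclohexane; the δ-lactone is then reduced and opened, and the oxolane is oxidised to the γ-lactone last.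

Key step: step 11

Remark: methyl (2E)-4,4-dimethoxybut-2-enoate and (2R)-but-3-ene-1,2-diol are taken as commercial (the ester is otherwise one Wittig step from dimethoxyacetaldehyde).

**Route**

Step 1
Reactants: 1 but-2-yn-1-ol
Product: 2 (2Z)-3-(4,4,5,5-tetramethyl-1,3,2-dioxaborolan-2-yl)but-2-en-1-ol
Conditions: CuCl (5 mol %), Xantphos (5 mol %), NaOt-Bu (10 mol %), B2pin2, MeOH, THF, rt
Reagents that add atoms: bis(pinacolato)diboron, CC1(C)OB(OC1(C)C)B1OC(C)(C)C(C)(C)O1
Why: Copper-catalysed borylcupration–protonation (formal syn-hydroboration) of the internal alkyne should place boron on the methyl-bearing carbon, away from the oxygenated carbon that stabilises the C–Cu bond, and the syn addition fixes boron trans to CH2OH, the geometry that later becomes the E-allyl unit.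

Step 2
Reactants: 2 (2Z)-3-(pinacolboryl)but-2-en-1-ol; 3 methyl (2E)-4,4-dimethoxybut-2-enoate
Product: 4 methyl (3S,4E)-3-(dimethoxymethyl)-6-hydroxy-4-methylhex-4-enoate
Conditions: [Rh(cod)OH]2 (2.5 mol %), (R)-BINAP (6 mol %), dioxane/H2O 10:1, 40 °C
Reagents that add atoms: none
Why: Rhodium-catalysed asymmetric conjugate addition (Hayashi–Miyaura reaction) should transfer the alkenyl group with retention of geometry, and the BINAP-bound alkenylrhodium selects the enoate face that sets C5 (the ligand enantiomer is assigned by the usual model for (E)-enoates and would be confirmed on the first run).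

Step 3
Reactants: 4 methyl (3S,4E)-3-(dimethoxymethyl)-6-hydroxy-4-methylhex-4-enoate
Product: 5 (3S,4E)-3-(dimethoxymethyl)-6-hydroxy-4-methylhex-4-enoic acid
Conditions: LiOH, THF/H2O, 0 °C to rt; then dilute HCl to pH 4 at 0 °C
Reagents that add atoms: lithium hydroxide, [Li+].[OH-]
Why: Saponification of the methyl ester, which leaves the base-stable acetal and the stereocentre untouched.

Step 4
Reactants: 5 (3S,4E)-3-(dimethoxymethyl)-6-hydroxy-4-methylhex-4-enoic acid
Product: 6 (4S)-4-[(2E)-4-hydroxybut-2-en-2-yl]-5-methoxyoxolan-2-one (both epimers at the acetal carbon)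
Conditions: PPTS (10 mol %), 4 Å MS, CH2Cl2, rt
Reagents that add atoms: none
Why: Acid-catalysed loss of methanol from the acetal gives an oxocarbenium ion that the carboxylic acid captures (5-exo), the known route to 5-alkoxy-γ-lactones (pseudo-esters); the E-alkene keeps the allylic hydroxyl out of reach and the acetal epimers do not matter.

Step 5
Reactants: 6 (4S)-4-[(2E)-4-hydroxybut-2-en-2-yl]-5-methoxyoxolan-2-one
Product: 7 (4S)-4-[(2E)-4-bromobut-2-en-2-yl]-5-methoxyoxolan-2-one
Conditions: CBr4, PPh3, CH2Cl2, 0 °C
Reagents that add atoms: carbon tetrabromide, BrC(Br)(Br)Br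
Why: Appel bromination of the primary allylic alcohol under neutral conditions, which the pseudo-ester should tolerate.

Step 6
Reactants: 8 (2R)-but-3-ene-1,2-diol
Product: 9 (2R)-1-(triphenylmethoxy)but-3-en-2-ol
Conditions: TrCl, Et3N, DMAP (cat.), CH2Cl2, 0 °C to rt
Reagents that add atoms: triphenylmethyl chloride, ClC(c1ccccc1)(c1ccccc1)c1ccccc1
Why: Tritylation is selective for the primary hydroxyl, and a trityl ether cannot migrate to the neighbouring alkoxide in the next step.

Step 7
Reactants: 9 (2R)-1-(triphenylmethoxy)but-3-en-2-ol; 10 3-chloro-2-(chloromethyl)prop-1-ene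
Product: 11 (2R)-2-{[2-(chloromethyl)prop-2-en-1-yl]oxy}-1-(triphenylmethoxy)but-3-ene
Conditions: NaH, THF, 0 °C; then 10 (3 equiv), Bu4NI (cat.), rt
Reagents that add atoms: none
Why: Williamson etherification of the secondary alkoxide with an excess of the symmetrical allylic dichloride, which does not involve the stereocentre.

Step 8
Reactants: 11 (2R)-2-{[2-(chloromethyl)prop-2-en-1-yl]oxy}-1-(triphenylmethoxy)but-3-ene
Product: 12 (2R)-4-(chloromethyl)-2-[(triphenylmethoxy)methyl]-2,5-dihydrofuran
Conditions: second-generation Grubbs catalyst (3 mol %), CH2Cl2, 40 °C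
Reagents that add atoms: none
Why: Ring-closing metathesis closes the 2,5-dihydrofuran (five-membered ring, trisubstituted alkene) with loss of ethene and tolerates the ether and the allylic chloride.

Step 9
Reactants: 12 (2R)-4-(chloromethyl)-2-[(triphenylmethoxy)methyl]-2,5-dihydrofuran
Product: 13 [(2R)-4-(chloromethyl)-2,5-dihydrofuran-2-yl]methanol
Conditions: TsOH·H2O (cat.), MeOH/CH2Cl2, rt
Reagents that add atoms: none
Why: Acid-catalysed methanolysis of the trityl ether, mild enough for the allylic ether and chloride.

Step 10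
Reactants: 13 [(2R)-4-(chloromethyl)-2,5-dihydrofuran-2-yl]methanol
Product: 14 (2R)-4-(chloromethyl)-2,5-dihydrofuran-2-carbaldehyde
Conditions: Dess–Martin periodinane, CH2Cl2, 0 °C to rt; crude product used at once
Reagents that add atoms: none
Why: Dess–Martin oxidation under neutral conditions, the aldehyde being used immediately because its α-centre (C8) is activated towards epimerisation and aromatisation.

Step 11
Reactants: 7 (4S)-4-[(2E)-4-bromobut-2-en-2-yl]-5-methoxyoxolan-2-one; 14 (2R)-4-(chloromethyl)-2,5-dihydrofuran-2-carbaldehyde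
Product: 17 tricyclic hydroxy lactone (cyclohexane C5–C10 bridged from C5 to C9 by CH2–C(=O)–O and cis-fused at C7–C8 to a 3-methylideneoxolane; C6–OH; stereocentres as in the target), via hydroxy pseudo-ester 15 (not isolated), via lactone aldehyde 16 (not isolated)
Conditions: In powder (2.5 equiv), Bu4NI (20 mol %), THF, 0 °C (7 added slowly), then 55 °C; aq. NH4Cl
Reagents that add atoms: none
Why: Proposed new method: zerovalent indium first converts the allylic bromide of 7 into an allylindium that adds through its γ-carbon C10 to the aldehyde of 14 (closest known type: indium-mediated Barbier allylation with prenyl-type bromides, and with bromomethyl-butenolides for the second bond); the indium alkoxide at O9 then attacks the pseudo-ester carbonyl C3 (6-exo-trig acyl substitution) to close the δ-lactone and expel the hemiacetal, which collapses to the C6 aldehyde, and only then does the iodide-activated allylic chloride give a second allylindium whose ring carbon C7 closes the cyclohexane on C6 (6-exo-trig carbonyl addition through a Zimmerman–Traxler chair). C9 should be set by chelation of trivalent indium between the aldehyde oxygen and the ring ether O8 (attack anti to C7, O9 syn to O8), and C10 by the chair transition state of the E-allyl unit (C5 equatorial, methyl axial). C6 and C7 should be set in the second chair transition state, which the lactone bridge forces into the conformer with C4 and O9 diaxial, so that O6 and C11 are both equatorial and trans, while the dihydrofuran ring fixes the allyl geometry and allows only attack from the face of its C9 substituent, giving the cis-fused oxolane. The selectivity needed is cross-coupling without self-coupling and C9–C10 before C6–C7; it is secured because 7 has no free carbonyl until the lactone has formed, 14 carries only a slow allylic chloride, and the aldehyde of 16 appears next to a nucleophile that reaches it intramolecularly. Isomers with the wrong configuration at C5, C8 or C9 cannot span the bicyclo[3.3.1] transition state and should not cyclise.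

Step 12
Reactants: 17 tricyclic hydroxy lactone
Product: 18 tricyclic lactone angelate (17 esterified at O6 with (2Z)-2-methylbut-2-enoic acid)
Conditions: angelic acid, 2,4,6-trichlorobenzoyl chloride, Et3N, toluene, rt; then 17, 60 °C
Reagents that add atoms: angelic acid, C/C=C(/C)C(=O)O
Why: Yamaguchi esterification of the only free hydroxyl (O6, equatorial while the lactone bridge holds the ring), run without DMAP to limit Z-to-E isomerisation of the angelate.

Step 13
Reactants: 18 tricyclic lactone angelate
Product: 19 bridged lactol angelate (C3 now CH(OH)–O9)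
Conditions: i-Bu2AlH (1.1 equiv), CH2Cl2, −78 °C; aq. potassium sodium tartrate
Reagents that add atoms: none
Why: Low-temperature DIBAL reduction stops at the lactol and should take the strained saturated δ-lactone ahead of the hindered conjugated ester, as in known lactone-to-lactol reductions in the presence of ester groups.

Step 14
Reactants: 19 bridged lactol angelate
Product: 20 (3aR,4S,5R,6S,7R,7aR)-6-ethenyl-7-hydroxy-6-methyl-3-methylidene-5-(3-oxoprop-1-en-2-yl)octahydro-1-benzofuran-4-yl (2Z)-2-methylbut-2-enoate
Conditions: CH2=NMe2+ I− (3 equiv), Et3N, CH2Cl2, rt to 40 °C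
Reagents that add atoms: N,N-dimethylmethylideneammonium iodide, C[N+](C)=C.[I-]
Why: Mannich reaction of the open hydroxy-aldehyde form with Eschenmoser's salt followed by β-elimination of dimethylamine (α-methylenation of an aldehyde) installs C15, and opening of the bridge lets the ring relax to the chair with the side chain equatorial and O9–H free.

Step 15
Reactants: 20 hydroxy enal angelate
Product: 21 (3aR,4S,5R,6S,7R,7aR)-6-ethenyl-6-methyl-3-methylidene-7-[(2-methylprop-2-enoyl)oxy]-5-(3-oxoprop-1-en-2-yl)octahydro-1-benzofuran-4-yl (2Z)-2-methylbut-2-enoate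
Conditions: methacrylic anhydride, Et3N, DMAP (cat.), CH2Cl2, 0 °C
Reagents that add atoms: methacrylic anhydride, CC(=C)C(=O)OC(=O)C(C)=C
Why: DMAP-catalysed acylation of the only remaining hydroxyl (O9), so no site selectivity is needed.

Step 16
Reactants: 21 oxolane diester
Product: 22 (3aR,4S,5R,6S,7R,7aR)-6-ethenyl-6-methyl-3-methylidene-7-[(2-methylprop-2-enoyl)oxy]-2-oxo-5-(3-oxoprop-1-en-2-yl)octahydro-1-benzofuran-4-yl (2Z)-2-methylbut-2-enoate (target)
Conditions: CrO3, 3,5-dimethylpyrazole, CH2Cl2, −20 °C
Reagents that add atoms: chromium trioxide, O=[Cr](=O)=O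
Why: Allylic oxidation of the CH2 group that is both allylic and next to the ring oxygen (C12), a known conversion of 3-methylideneoxolanes into α-methylene-γ-butyrolactones with chromium trioxide–amine reagents; the electron-poor alkenes of the enal and the two esters have no comparably activated C–H bond.

**Compound list**

1 | but-2-yn-1-ol | CC#CCO | starting material
2 | (2Z)-3-(4,4,5,5-tetramethyl-1,3,2-dioxaborolan-2-yl)but-2-en-1-ol | C/C(B1OC(C)(C)C(C)(C)O1)=C\CO | intermediate
3 | methyl (2E)-4,4-dimethoxybut-2-enoate | COC(=O)/C=C/C(OC)OC | starting material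
4 | methyl (3S,4E)-3-(dimethoxymethyl)-6-hydroxy-4-methylhex-4-enoate | COC(=O)C[C@H](C(OC)OC)/C(C)=C/CO | intermediate
5 | (3S,4E)-3-(dimethoxymethyl)-6-hydroxy-4-methylhex-4-enoic acid | OC(=O)C[C@H](C(OC)OC)/C(C)=C/CO | intermediate
6 | (4S)-4-[(2E)-4-hydroxybut-2-en-2-yl]-5-methoxyoxolan-2-one (acetal epimers) | COC1OC(=O)C[C@H]1/C(C)=C/CO | intermediate
7 | (4S)-4-[(2E)-4-bromobut-2-en-2-yl]-5-methoxyoxolan-2-one (acetal epimers) | COC1OC(=O)C[C@H]1/C(C)=C/CBr | intermediate
8 | (2R)-but-3-ene-1,2-diol | C=C[C@H](CO)O | starting material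
9 | (2R)-1-(triphenylmethoxy)but-3-en-2-ol | C=C[C@H](COC(c1ccccc1)(c1ccccc1)c1ccccc1)O | intermediate
10 | 3-chloro-2-(chloromethyl)prop-1-ene | C=C(CCl)CCl | starting material
11 | (2R)-2-{[2-(chloromethyl)prop-2-en-1-yl]oxy}-1-(triphenylmethoxy)but-3-ene | C=C[C@H](COC(c1ccccc1)(c1ccccc1)c1ccccc1)OCC(=C)CCl | intermediate
12 | (2R)-4-(chloromethyl)-2-[(triphenylmethoxy)methyl]-2,5-dihydrofuran | C(OC[C@@H]1OCC(CCl)=C1)(c1ccccc1)(c1ccccc1)c1ccccc1 | intermediate
13 | [(2R)-4-(chloromethyl)-2,5-dihydrofuran-2-yl]methanol | OC[C@@H]1OCC(CCl)=C1 | intermediate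
14 | (2R)-4-(chloromethyl)-2,5-dihydrofuran-2-carbaldehyde | O=C[C@@H]1OCC(CCl)=C1 | intermediate
15 | (4S)-4-[(1R,2S)-1-[(2R)-4-(chloromethyl)-2,5-dihydrofuran-2-yl]-1-hydroxy-2-methylbut-3-en-2-yl]-5-methoxyoxolan-2-one | C=C[C@@](C)([C@@H]2CC(=O)OC2OC)[C@@H](O)[C@@H]3OCC(CCl)=C3 | intermediate
16 | (4S,5S,6R)-6-[(2R)-4-(chloromethyl)-2,5-dihydrofuran-2-yl]-5-ethenyl-5-methyl-2-oxooxane-4-carbaldehyde | C=C[C@@]1(C)[C@@H](C=O)CC(=O)O[C@H]1[C@@H]2OCC(CCl)=C2 | intermediate
17 | tricyclic hydroxy lactone: cyclohexane C5–C10 with C6–OH, C10 methyl and vinyl, bridge C5–CH2–C(=O)–O–C9, and cis-fused 3-methylideneoxolane at C7–C8; stereocentres as in 22 | C=C[C@@]1(C)[C@H](CC(=O)O3)[C@H](O)[C@H]2C(=C)CO[C@H]2[C@@H]13 | intermediate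
18 | O6-angelate of 17 | C=C[C@@]1(C)[C@H](CC(=O)O3)[C@H](OC(=O)/C(C)=C\C)[C@H]2C(=C)CO[C@H]2[C@@H]13 | intermediate
19 | bridged lactol of 18 (C3 as CH(OH)–O9, anomers) | C=C[C@@]1(C)[C@H](CC(O)O3)[C@H](OC(=O)/C(C)=C\C)[C@H]2C(=C)CO[C@H]2[C@@H]13 | intermediate
20 | (3aR,4S,5R,6S,7R,7aR)-6-ethenyl-7-hydroxy-6-methyl-3-methylidene-5-(3-oxoprop-1-en-2-yl)octahydro-1-benzofuran-4-yl (2Z)-2-methylbut-2-enoate | C=C[C@@]1(C)[C@H](C(=C)C=O)[C@H](OC(=O)/C(C)=C\C)[C@H]2C(=C)CO[C@H]2[C@@H]1O | intermediate
21 | (3aR,4S,5R,6S,7R,7aR)-6-ethenyl-6-methyl-3-methylidene-7-[(2-methylprop-2-enoyl)oxy]-5-(3-oxoprop-1-en-2-yl)octahydro-1-benzofuran-4-yl (2Z)-2-methylbut-2-enoate | C=C[C@@]1(C)[C@H](C(=C)C=O)[C@H](OC(=O)/C(C)=C\C)[C@H]2C(=C)CO[C@H]2[C@@H]1OC(=O)C(=C)C | intermediate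
22 | (3aR,4S,5R,6S,7R,7aR)-6-ethenyl-6-methyl-3-methylidene-7-[(2-methylprop-2-enoyl)oxy]-2-oxo-5-(3-oxoprop-1-en-2-yl)octahydro-1-benzofuran-4-yl (2Z)-2-methylbut-2-enoate | C=C[C@@]1(C)[C@H](C(=C)C=O)[C@H](OC(=O)/C(C)=C\C)[C@H]2C(=C)C(=O)O[C@H]2[C@@H]1OC(=O)C(=C)C | target

**Summary**

Total step count: 16. Longest linear sequence: 11 steps (steps 1–5 or 6–10, then 11–16).

**Steps most likely to fail**

1. Step 11 (proposed new method). The order of events may break down: early metalation of the allylic chloride would give self-coupling, incomplete chelation would give Felkin addition at C9, the O9 alkoxide may etherify the allylic chloride, and trivalent indium may ionise the pseudo-ester acetal before the lactone has formed. The fallback separates the events with known reactions. From 7 and 14, the indium-mediated Barbier allylation alone in THF/H2O at 0 °C gives hydroxy pseudo-ester 15, which is isolated. Catalytic DBU in CH2Cl2 effects the translactonisation to lactone aldehyde 16, which is isolated. NaI in acetone exchanges the chloride to give the allylic iodide F1, and an intramolecular Nozaki–Hiyama–Kishi allylation (CrCl2, THF, rt) closes the cyclohexane through the same lactone-locked chair and returns to the route at 17.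

2. Step 16. The late allylic oxidation may over-oxidise the substrate or attack the aldehyde or another allylic position. The fallback sets out from 21: SeO2 (cat.)/t-BuOOH allylic hydroxylation at C12 gives the lactol F2, and Ag2CO3 on Celite (Fétizon oxidation) converts lactol F2 into 22.

3. Step 13. The hydride may also reduce or cleave the angelate, or over-reduce the lactone to the diol. The fallback sets out from 17 and moves the angeloylation to the end. TESOTf/2,6-lutidine gives the silyl ether F3. DIBAL at −78 °C, with no ester present, gives the lactol F4. Eschenmoser methylenation gives the enal F5. Methacrylic anhydride/DMAP gives the methacrylate F6. HF·pyridine gives the hydroxy methacrylate F7. Yamaguchi angeloylation of F7 returns to the route at 21.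

Further compounds
F1 | step 11 | (4S,5S,6R)-5-ethenyl-6-[(2R)-4-(iodomethyl)-2,5-dihydrofuran-2-yl]-5-methyl-2-oxooxane-4-carbaldehyde | C=C[C@@]1(C)[C@@H](C=O)CC(=O)O[C@H]1[C@@H]2OCC(CI)=C2
F2 | step 16 | C12 lactol of 21 (2-hydroxy-3-methylideneoxolane in place of the oxolane, anomers) | C=C[C@@]1(C)[C@H](C(=C)C=O)[C@H](OC(=O)/C(C)=C\C)[C@H]2C(=C)C(O)O[C@H]2[C@@H]1OC(=O)C(=C)C
F3 | step 13 | O6-triethylsilyl ether of 17 | C=C[C@@]1(C)[C@H](CC(=O)O3)[C@H](O[Si](CC)(CC)CC)[C@H]2C(=C)CO[C@H]2[C@@H]13
F4 | step 13 | bridged lactol of F3 (anomers) | C=C[C@@]1(C)[C@H](CC(O)O3)[C@H](O[Si](CC)(CC)CC)[C@H]2C(=C)CO[C@H]2[C@@H]13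
F5 | step 13 | O6-triethylsilyl hydroxy enal (analogue of 20 with OSiEt3 at C6) | C=C[C@@]1(C)[C@H](C(=C)C=O)[C@H](O[Si](CC)(CC)CC)[C@H]2C(=C)CO[C@H]2[C@@H]1O
F6 | step 13 | O9-methacrylate of F5 | C=C[C@@]1(C)[C@H](C(=C)C=O)[C@H](O[Si](CC)(CC)CC)[C@H]2C(=C)CO[C@H]2[C@@H]1OC(=O)C(=C)C
F7 | step 13 | O9-methacrylate with free O6–H (21 without the angeloyl group) | C=C[C@@]1(C)[C@H](C(=C)C=O)[C@H](O)[C@H]2C(=C)CO[C@H]2[C@@H]1OC(=O)C(=C)C
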